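**Strategy.** Everything rests on cutting the C1–O bond: C1 is the benzylic carbon para to the free phenol of the guaiacyl ring (ring A), and the oxygen on C3 lies 1,3 to it across C2, which carries the syringyl ring (ring B). In one operation, anodic oxidation of ring A turns the C1 methylene into a para-quinone methide that the C3 tert-butyl carbonate captures, closing a trans-4,5-diaryl-1,3-dioxan-2-one and setting C1 from the existing C2 centre. The precursor is an (S)-2,3-diarylpropyl tert-butyl carbonate with ring A as free phenol and ring B as aryl acetate, made by Perkin condensation and asymmetric hydrogenation. Ring A is then silylated before the carbonate is opened.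

Key step: step 7

Remark (labels): the chain carbons are C1 (on ring A), C2 (on ring B) and C3 (CH2O); the target is (1S,2S), which corresponds to the trans (4S,5S) cyclic carbonate.

Remark (endgame): a benzylic carbonate para to a phenoxide is expelled by 1,6-elimination, and the resulting quinone methide would add methanol at C1 without stereocontrol. The ring A phenol is therefore capped before the carbonate is opened in base, and uncapped last.

**Route**

Step 1
Reactants: 1 vanillin
Product: 2 4-benzyloxy-3-methoxybenzaldehyde
Conditions: BnBr, K2CO3, DMF, 60 °C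
Reagents that add atoms: benzyl bromide, BrCc1ccccc1
Why: Williamson ether synthesis on the phenoxide of vanillin is routine, and the benzyl ether keeps ring A distinct from ring B until step 6.

Step 2
Reactants: 2 4-benzyloxy-3-methoxybenzaldehyde; 3 homosyringic acid
Product: 5 (E)-2-(4-acetoxy-3,5-dimethoxyphenyl)-3-(4-benzyloxy-3-methoxyphenyl)prop-2-enoic acid, via mixed anhydride 4 (not isolated)
Conditions: Ac2O, Et3N, 110 °C; then H2O, 80 °C; dilute HCl, crystallisation
Reagents that add atoms: acetic anhydride, CC(=O)OC(C)=O
Why: Perkin condensation (Oglialoro variant): acetic anhydride acetylates the ring B phenol and turns the acid into the enolisable mixed anhydride 4, which condenses with the non-enolisable aldehyde and dehydrates under thermodynamic control to the (E)-acid with the two aryl groups cis.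

Step 3
Reactants: 5 (E)-2-(4-acetoxy-3,5-dimethoxyphenyl)-3-(4-benzyloxy-3-methoxyphenyl)prop-2-enoic acid
Product: 6 (S)-2-(4-acetoxy-3,5-dimethoxyphenyl)-3-(4-benzyloxy-3-methoxyphenyl)propanoic acid
Conditions: H2 (50 bar), Ru(OAc)2(BINAP) (1 mol %, ligand of the hand that gives (S)-6), MeOH, 40 °C
Reagents that add atoms: none
Why: Asymmetric hydrogenation of an α,β-unsaturated carboxylic acid with a BINAP ruthenium diacetate proceeds through the chelating carboxylate, so the ligand decides the face from which hydrogen reaches C2 of the geometrically pure (E)-olefin and sets the (S) centre; the ligand enantiomer that furnishes this configuration is chosen by a test run, while the benzyl ether and aryl acetate are inert to this homogeneous catalyst.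

Step 4
Reactants: 6 (S)-2-(4-acetoxy-3,5-dimethoxyphenyl)-3-(4-benzyloxy-3-methoxyphenyl)propanoic acid
Product: 7 4-[(2S)-1-(4-benzyloxy-3-methoxyphenyl)-3-hydroxypropan-2-yl]-2,6-dimethoxyphenyl acetate
Conditions: BH3·THF, THF, 0 °C to rt; MeOH quench, aqueous work-up
Reagents that add atoms: none
Why: Chemoselective borane reduction: borane reduces a free carboxylic acid far faster than an aryl ester, so the ring B acetate should survive, and the non-basic medium leaves the benzylic C2 centre unracemised.

Step 5
Reactants: 7 4-[(2S)-1-(4-benzyloxy-3-methoxyphenyl)-3-hydroxypropan-2-yl]-2,6-dimethoxyphenyl acetate; 8 di-tert-butyl dicarbonate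
Product: 9 (S)-2-(4-acetoxy-3,5-dimethoxyphenyl)-3-(4-benzyloxy-3-methoxyphenyl)propyl tert-butyl carbonate
Conditions: Boc2O (1.5 equiv), DMAP (0.1 equiv), CH2Cl2, 0 °C to rt
Reagents that add atoms: di-tert-butyl dicarbonate (8), CC(C)(C)OC(=O)OC(=O)OC(C)(C)C
Why: DMAP-catalysed acyl transfer from the dicarbonate to the unhindered primary alcohol gives the mixed tert-butyl carbonate under conditions too mild to disturb the aryl acetate or C2.

Step 6
Reactants: 9 (S)-2-(4-acetoxy-3,5-dimethoxyphenyl)-3-(4-benzyloxy-3-methoxyphenyl)propyl tert-butyl carbonate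
Product: 10 (S)-2-(4-acetoxy-3,5-dimethoxyphenyl)-3-(4-hydroxy-3-methoxyphenyl)propyl tert-butyl carbonate
Conditions: H2 (1 atm), Pd/C (10 wt %), EtOAc, rt
Reagents that add atoms: none
Why: Hydrogenolysis of the aryl benzyl ether over palladium frees the ring A phenol, while the tert-butyl carbonate, the aryl acetate and the two benzylic carbons (neither bears a heteroatom) are not cleaved.

Step 7
Reactants: 10 (S)-2-(4-acetoxy-3,5-dimethoxyphenyl)-3-(4-hydroxy-3-methoxyphenyl)propyl tert-butyl carbonate
Product: 12 (4S,5S)-5-(4-acetoxy-3,5-dimethoxyphenyl)-4-(4-hydroxy-3-methoxyphenyl)-1,3-dioxan-2-one, via quinone methide 11 (not isolated)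
Conditions: undivided cell, graphite anode, Pt cathode, Bu4NBF4 (0.1 M), MeCN/(CF3)2CHOH 4:1, 2,6-lutidine (2 equiv), substrate 10 mM, constant current, 2.1–2.2 F/mol, 0 °C
Reagents that add atoms: none
Why: Proposed new method: proton-coupled two-electron oxidation of the ring A phenol, with 2,6-lutidine as proton shuttle, followed by loss of a C1 proton should give para-quinone methide 11, whose C1 becomes strongly electrophilic when hexafluoroisopropanol hydrogen-bonds to the dienone oxygen; the carbonyl oxygen of the C3 carbonate then adds to C1 as ring A rearomatises, the tert-butyl group leaves as isobutene, and the released protons are reduced to hydrogen at the cathode. The closest known reaction types are the anodic benzylic oxygenation of 4-alkylphenols by way of para-quinone methides and the closure of tert-butyl carbonates onto oxidatively formed benzylic cations, which have not been joined on a 4-alkylguaiacol. The one ring closes in a 6-exo-trig mode, since the exocyclic C1=C bond of the quinone methide stays outside the new 1,3-dioxan-2-one. The new C1 centre is controlled by the existing C2 centre: allylic 1,3-strain keeps C2–H in the plane of the quinone methide, the tether attacks from its own face, and the half-chair (the O–C(=O)–O unit is planar) places both aryl groups pseudo-equatorial, which is also the thermodynamically preferred trans (4S,5S) isomer. The step needs oxidation of ring A only, secured by leaving that phenol free while ring B is an aryl acetate expected to oxidise at a clearly higher potential so that C2–H is not activated, and it needs carbonate capture to outrun loss of the C2 proton to a stilbene, which the six-membered intramolecular delivery and the weakly basic, strongly ionising medium should favour. Stopping close to two faradays per mole should limit further oxidation of the product, whose benzylic carbonate makes its phenol harder to oxidise than that of 10.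

Step 8
Reactants: 12 (4S,5S)-5-(4-acetoxy-3,5-dimethoxyphenyl)-4-(4-hydroxy-3-methoxyphenyl)-1,3-dioxan-2-one
Product: 13 (4S,5S)-5-(4-acetoxy-3,5-dimethoxyphenyl)-4-[3-methoxy-4-(triisopropylsilyloxy)phenyl]-1,3-dioxan-2-one
Conditions: TIPSCl (1.3 equiv), imidazole (2.5 equiv), DMF, 0 °C to rt
Reagents that add atoms: triisopropylsilyl chloride, CC(C)[Si](Cl)(C(C)C)C(C)C
Why: Phenol silylation with a silyl chloride and imidazole: in DMF imidazole does not ionise the phenol to any real extent, so the carbonate is not expelled, and the bulky silyl ether then blocks quinone methide formation in the basic step that follows.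

Step 9
Reactants: 13 (4S,5S)-5-(4-acetoxy-3,5-dimethoxyphenyl)-4-[3-methoxy-4-(triisopropylsilyloxy)phenyl]-1,3-dioxan-2-one
Product: 14 (1S,2S)-2-(4-hydroxy-3,5-dimethoxyphenyl)-1-[3-methoxy-4-(triisopropylsilyloxy)phenyl]propane-1,3-diol
Conditions: K2CO3 (0.5 equiv), MeOH, argon, 0 °C to rt; NH4Cl work-up
Reagents that add atoms: none
Why: Base-catalysed transesterification: methoxide attacks only the carbonyl carbons, so the cyclic carbonate and the aryl acetate are removed with the C1–O bond and C2 untouched, while the hindered aryl triisopropylsilyl ether is expected to persist in cold carbonate/methanol.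

Step 10
Reactants: 14 (1S,2S)-2-(4-hydroxy-3,5-dimethoxyphenyl)-1-[3-methoxy-4-(triisopropylsilyloxy)phenyl]propane-1,3-diol
Product: 15 (1S,2S)-1-(4-hydroxy-3-methoxyphenyl)-2-(4-hydroxy-3,5-dimethoxyphenyl)propane-1,3-diol
Conditions: Bu4NF (1.2 equiv), AcOH (1.2 equiv), THF, 0 °C
Reagents that add atoms: none
Why: Fluoride-induced desilylation of the aryl silyl ether, buffered with acetic acid so that the phenoxide is protonated at once; a benzylic hydroxyl is too poor a leaving group for quinone methide formation at 0 °C, so both stereocentres should be retained.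

**Compound list**

1 | vanillin | COc1cc(C=O)ccc1O | starting material
2 | 4-benzyloxy-3-methoxybenzaldehyde | COc1cc(C=O)ccc1OCc1ccccc1 | intermediate
3 | homosyringic acid (4-hydroxy-3,5-dimethoxyphenylacetic acid) | COc1cc(CC(=O)O)cc(OC)c1O | starting material
4 | acetic 2-(4-acetoxy-3,5-dimethoxyphenyl)acetic anhydride (formed in the flask) | COc1cc(CC(=O)OC(C)=O)cc(OC)c1OC(C)=O | intermediate
5 | (E)-2-(4-acetoxy-3,5-dimethoxyphenyl)-3-(4-benzyloxy-3-methoxyphenyl)prop-2-enoic acid (aryl groups cis) | COc1cc(/C=C(/C(=O)O)c2cc(OC)c(OC(C)=O)c(OC)c2)ccc1OCc1ccccc1 | intermediate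
6 | (S)-2-(4-acetoxy-3,5-dimethoxyphenyl)-3-(4-benzyloxy-3-methoxyphenyl)propanoic acid | COc1cc(C[C@H](C(=O)O)c2cc(OC)c(OC(C)=O)c(OC)c2)ccc1OCc1ccccc1 | intermediate
7 | 4-[(2S)-1-(4-benzyloxy-3-methoxyphenyl)-3-hydroxypropan-2-yl]-2,6-dimethoxyphenyl acetate | COc1cc(C[C@H](CO)c2cc(OC)c(OC(C)=O)c(OC)c2)ccc1OCc1ccccc1 | intermediate
8 | di-tert-butyl dicarbonate | CC(C)(C)OC(=O)OC(=O)OC(C)(C)C | starting material
9 | (S)-2-(4-acetoxy-3,5-dimethoxyphenyl)-3-(4-benzyloxy-3-methoxyphenyl)propyl tert-butyl carbonate | COc1cc(C[C@H](COC(=O)OC(C)(C)C)c2cc(OC)c(OC(C)=O)c(OC)c2)ccc1OCc1ccccc1 | intermediate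
10 | (S)-2-(4-acetoxy-3,5-dimethoxyphenyl)-3-(4-hydroxy-3-methoxyphenyl)propyl tert-butyl carbonate | COc1cc(C[C@H](COC(=O)OC(C)(C)C)c2cc(OC)c(OC(C)=O)c(OC)c2)ccc1O | intermediate
11 | (S)-2-(4-acetoxy-3,5-dimethoxyphenyl)-3-(3-methoxy-4-oxocyclohexa-2,5-dien-1-ylidene)propyl tert-butyl carbonate (para-quinone methide, exocyclic double-bond geometry not assigned, formed in the flask) | COC1=CC(=C[C@H](COC(=O)OC(C)(C)C)c2cc(OC)c(OC(C)=O)c(OC)c2)C=CC1=O | intermediate
12 | (4S,5S)-5-(4-acetoxy-3,5-dimethoxyphenyl)-4-(4-hydroxy-3-methoxyphenyl)-1,3-dioxan-2-one (trans) | COc1cc([C@H]2OC(=O)OC[C@@H]2c3cc(OC)c(OC(C)=O)c(OC)c3)ccc1O | intermediate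
13 | (4S,5S)-5-(4-acetoxy-3,5-dimethoxyphenyl)-4-[3-methoxy-4-(triisopropylsilyloxy)phenyl]-1,3-dioxan-2-one | COc1cc([C@H]2OC(=O)OC[C@@H]2c3cc(OC)c(OC(C)=O)c(OC)c3)ccc1O[Si](C(C)C)(C(C)C)C(C)C | intermediate
14 | (1S,2S)-2-(4-hydroxy-3,5-dimethoxyphenyl)-1-[3-methoxy-4-(triisopropylsilyloxy)phenyl]propane-1,3-diol | COc1cc([C@@H](O)[C@H](CO)c2cc(OC)c(O)c(OC)c2)ccc1O[Si](C(C)C)(C(C)C)C(C)C | intermediate
15 | (1S,2S)-1-(4-hydroxy-3-methoxyphenyl)-2-(4-hydroxy-3,5-dimethoxyphenyl)propane-1,3-diol (CNP0148667.1) | COc1cc([C@@H](O)[C@H](CO)c2cc(OC)c(O)c(OC)c2)ccc1O | target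

**Step count and risks**

Total steps: 10. Longest linear sequence: 10 (vanillin to target; homosyringic acid enters at step 2 and di-tert-butyl dicarbonate at step 5).

1. Step 7 (proposed new method). The oxidation may divert into coupling of phenoxyl radicals, the quinone methide may lose the C2 proton and tautomerise to a conjugated stilbene before the carbonate closes, or the product may be oxidised further.

 Fallback with known chemistry, making the C1–O bond by hydroboration instead of C–H oxidation. It sets out from acid 5. Alane (LiAlH4/AlCl3, THF, 0 °C) reduces the acid without touching the olefin and cleaves the acetate, giving the allylic alcohol (E)-3-(4-benzyloxy-3-methoxyphenyl)-2-(4-hydroxy-3,5-dimethoxyphenyl)prop-2-en-1-ol F1. TBSCl and imidazole in DMF give the bis(silyl) ether tert-butyl{[(E)-3-(4-benzyloxy-3-methoxyphenyl)-2-(4-tert-butyldimethylsilyloxy-3,5-dimethoxyphenyl)prop-2-en-1-yl]oxy}dimethylsilane F2. Hydroboration with monoisopinocampheylborane (THF, −25 °C; then NaBO3·4H2O) puts boron on the less substituted C1 and hydrogen on C2 by syn addition. With the aryl groups cis on the olefin this fixes the relative configuration of the target, and the antipode of the borane is chosen on a test scale to give (1S,2S)-1-(4-benzyloxy-3-methoxyphenyl)-3-(tert-butyldimethylsilyloxy)-2-(4-tert-butyldimethylsilyloxy-3,5-dimethoxyphenyl)propan-1-ol F3. Bu4NF/AcOH in THF removes both silyl groups to give (1S,2S)-1-(4-benzyloxy-3-methoxyphenyl)-2-(4-hydroxy-3,5-dimethoxyphenyl)propane-1,3-diol F4. Hydrogenolysis (H2, Pd/C, EtOAc) then comes back to the route at target 15.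

2. Step 3. Facial selectivity or turnover may be poor for a hindered trisubstituted α-aryl acrylic acid, and the sense of induction is not secured in advance.

 Fallback by classical resolution instead of asymmetric catalysis. It sets out from 5. Hydrogenation with an achiral catalyst that spares the benzyl ether (H2, Pd/C poisoned with pyridine, EtOAc) gives racemic 2-(4-acetoxy-3,5-dimethoxyphenyl)-3-(4-benzyloxy-3-methoxyphenyl)propanoic acid F5. Salt formation with 1-phenylethylamine (antipode and solvent chosen by screening) and fractional crystallisation give the less soluble salt of the (S)-acid, 1-phenylethylammonium (S)-2-(4-acetoxy-3,5-dimethoxyphenyl)-3-(4-benzyloxy-3-methoxyphenyl)propanoate F6. Cold dilute HCl liberates the acid, and the fallback comes back to the route at 6.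

3. Step 4. The ring B acetate may be partly reduced by borane or lost by solvolysis during the quench, which would erase the difference between the two phenols that step 7 depends on.

 Fallback by full reduction and selective re-protection instead of chemoselective reduction. It sets out from 6. LiAlH4 (THF, 0 °C) reduces the acid and cleaves the acetate on purpose, giving 4-[(2S)-1-(4-benzyloxy-3-methoxyphenyl)-3-hydroxypropan-2-yl]-2,6-dimethoxyphenol F7. Acetic anhydride (1.05 equiv) in cold aqueous NaOH then acetylates only the phenoxide, which reacts far faster than the neutral primary alcohol, and the fallback comes back to the route at 7.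

**Further compounds**

F1 | step 7 | (E)-3-(4-benzyloxy-3-methoxyphenyl)-2-(4-hydroxy-3,5-dimethoxyphenyl)prop-2-en-1-ol | COc1cc(/C=C(/CO)c2cc(OC)c(O)c(OC)c2)ccc1OCc1ccccc1
F2 | step 7 | tert-butyl{[(E)-3-(4-benzyloxy-3-methoxyphenyl)-2-(4-tert-butyldimethylsilyloxy-3,5-dimethoxyphenyl)prop-2-en-1-yl]oxy}dimethylsilane | COc1cc(/C=C(/CO[Si](C)(C)C(C)(C)C)c2cc(OC)c(O[Si](C)(C)C(C)(C)C)c(OC)c2)ccc1OCc1ccccc1
F3 | step 7 | (1S,2S)-1-(4-benzyloxy-3-methoxyphenyl)-3-(tert-butyldimethylsilyloxy)-2-(4-tert-butyldimethylsilyloxy-3,5-dimethoxyphenyl)propan-1-ol | COc1cc([C@@H](O)[C@H](CO[Si](C)(C)C(C)(C)C)c2cc(OC)c(O[Si](C)(C)C(C)(C)C)c(OC)c2)ccc1OCc1ccccc1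
F4 | step 7 | (1S,2S)-1-(4-benzyloxy-3-methoxyphenyl)-2-(4-hydroxy-3,5-dimethoxyphenyl)propane-1,3-diol | COc1cc([C@@H](O)[C@H](CO)c2cc(OC)c(O)c(OC)c2)ccc1OCc1ccccc1
F5 | step 3 | racemic 2-(4-acetoxy-3,5-dimethoxyphenyl)-3-(4-benzyloxy-3-methoxyphenyl)propanoic acid | COc1cc(CC(C(=O)O)c2cc(OC)c(OC(C)=O)c(OC)c2)ccc1OCc1ccccc1
F6 | step 3 | 1-phenylethylammonium (S)-2-(4-acetoxy-3,5-dimethoxyphenyl)-3-(4-benzyloxy-3-methoxyphenyl)propanoate (one enantiomer of the amine, its stereochemistry not shown) | COc1cc(C[C@H](C(=O)[O-])c2cc(OC)c(OC(C)=O)c(OC)c2)ccc1OCc1ccccc1.CC([NH3+])c1ccccc1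
F7 | step 4 | 4-[(2S)-1-(4-benzyloxy-3-methoxyphenyl)-3-hydroxypropan-2-yl]-2,6-dimethoxyphenol | COc1cc(C[C@H](CO)c2cc(OC)c(O)c(OC)c2)ccc1OCc1ccccc1
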